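**Assumption:** the SMILES is taken as the full definition of the target. Sesquiterpene numbering is used throughout: ring C7 (bears C11), C8 (bears the lactone O), C9 (CH2), C10 (CHMe), C1 (bears the side chain), C5 (=C–Me), C6 (=CH); lactone C11/C12/C13; side chain C2 (O-angeloyl), C3, C4 (OAc). The target is 7R,8R,10R,1S,2S. Abbreviations: TBS = tert-butyldimethylsilyl, TBDPS = tert-butyldiphenylsilyl, TES = triethylsilyl, PMB = 4-methoxybenzyl.

## Retrosynthetic overview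

1. Target 42 ⇐ diol 38: lipase acetylation of the primary OH, then Yamaguchi angeloylation of the secondary OH; the exo-methylene comes from Eschenmoser methylenation of lactone 34.
2. 34 ⇐ 33 by ring-closing metathesis (C5=C6). The cycloheptene is the last ring formed; the cis γ-lactone (oxidative lactonisation of 1,4-diol 31) is closed just before it.
3. 31 ⇐ δ-lactone 19, a temporary ring (C5 carbonyl, C8 oxygen) used as a template: aldol, oxidation and chelate-controlled reduction set C1/C2; Weinreb opening, MeMgBr and methylenation give the isopropenyl group.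
4. 19 ⇐ β-keto ester 7: Noyori hydrogenation (C8) and Fráter–Seebach allylation (C7); allyl becomes CH2CH2OPMB and the ester becomes vinyl via temporary butyrolactone 13.
5. 7 ⇐ dimethyl 3-methylglutarate 1: esterase desymmetrisation sets C10, the first stereocentre.

## Route

Step 1
Reactants: 1 dimethyl 3-methylpentanedioate
Product: 2 (3R)-5-methoxy-3-methyl-5-oxopentanoic acid
Conditions: pig liver esterase (a carboxylesterase), pH 7 phosphate buffer/MeOH (4:1), −10 °C, pH-stat with 1 M NaOH; then HCl to pH 2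
Reagents that add atoms: water (O)
Why: Enzymatic desymmetrisation of the prochiral diester hydrolyses one enantiotopic ester only, setting C10 catalytically as the (R)-half-ester; material from the minor enantiomer becomes a separable diastereomer after step 6.

Step 2
Reactants: 2 (3R)-5-methoxy-3-methyl-5-oxopentanoic acid
Product: 4 (4S)-4-methyloxan-2-one, via hydroxy acid 3 (not isolated)
Conditions: LiOH (1.0 equiv), THF, 0 °C; LiBH4 (2.5 equiv), THF, reflux; then 2 M HCl, rt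
Reagents that add atoms: none
Why: Chemoselective borohydride reduction of the ester in the presence of the carboxylate, then acid lactonisation, so the former acid carbon becomes C8 and the reduced arm C5; C10 is untouched.

Step 3
Reactants: 4 (4S)-4-methyloxan-2-one
Product: 5 (3S)-5-hydroxy-N-methoxy-N,3-dimethylpentanamide
Conditions: MeNH(OMe)·HCl (3 equiv), AlMe3 (3 equiv), CH2Cl2, 0 °C → rt; Rochelle salt work-up; crude used at once
Reagents that add atoms: N,O-dimethylhydroxylamine hydrochloride (CNOC.Cl)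
Why: Weinreb aminolysis of the lactone with the aluminium amide opens the ring to the hydroxy Weinreb amide without touching C10.

Step 4
Reactants: 5 (3S)-5-hydroxy-N-methoxy-N,3-dimethylpentanamide
Product: 6 (3S)-5-(TBDPS-oxy)-N-methoxy-N,3-dimethylpentanamide
Conditions: TBDPSCl (1.2 equiv), imidazole (2.5 equiv), DMF, 0 °C → rt
Reagents that add atoms: tert-butyldiphenylsilyl chloride (CC(C)(C)[Si](Cl)(c1ccccc1)c1ccccc1)
Why: Silylation blocks relactonisation and masks C5–OH with a group that survives hydrogenation, LDA, ozone and DIBAL-H.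

Step 5
Reactants: 6 (3S)-5-(TBDPS-oxy)-N-methoxy-N,3-dimethylpentanamide
Product: 7 methyl (5S)-7-(TBDPS-oxy)-5-methyl-3-oxoheptanoate
Conditions: MeOAc (3 equiv), LDA (3 equiv), THF, −78 °C; add 6, −78 → −40 °C; AcOH quench
Reagents that add atoms: methyl acetate (CC(=O)OC)
Why: Crossed Claisen acylation of the ester enolate by the Weinreb amide stops at the β-keto ester because the tetrahedral chelate is stable, adding C7 and C6.

Step 6
Reactants: 7 methyl (5S)-7-(TBDPS-oxy)-5-methyl-3-oxoheptanoate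
Product: 8 methyl (3R,5S)-7-(TBDPS-oxy)-3-hydroxy-5-methylheptanoate
Conditions: H2 (10 bar), RuCl2[(R)-BINAP] (0.5 mol%), MeOH, 50 °C
Reagents that add atoms: none
Why: Noyori asymmetric hydrogenation of the β-keto ester is catalyst-controlled, and (R)-BINAP gives the (3R)-carbinol (C8) in the same sense as (R)-methyl 3-hydroxybutanoate.

Step 7
Reactants: 8 methyl (3R,5S)-7-(TBDPS-oxy)-3-hydroxy-5-methylheptanoate
Product: 9 methyl (2R,3R,5S)-2-allyl-7-(TBDPS-oxy)-3-hydroxy-5-methylheptanoate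
Conditions: LDA (2.3 equiv), THF, −78 → −20 °C; allyl bromide (2 equiv), DMPU, −78 → −15 °C; AcOH quench
Reagents that add atoms: allyl bromide (C=CCBr)
Why: Fráter–Seebach alkylation: the chelated dianion is allylated anti to the alkoxide substituent, setting C7 with the anti C7/C8 relationship that corresponds to the cis lactone.

Step 8
Reactants: 9 methyl (2R,3R,5S)-2-allyl-7-(TBDPS-oxy)-3-hydroxy-5-methylheptanoate
Product: 10 methyl (2R,3R,5S)-2-allyl-3-(TBS-oxy)-7-(TBDPS-oxy)-5-methylheptanoate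
Conditions: TBSOTf (1.3 equiv), 2,6-lutidine (2 equiv), CH2Cl2, −78 → 0 °C
Reagents that add atoms: tert-butyldimethylsilyl triflate (CC(C)(C)[Si](C)(C)OS(=O)(=O)C(F)(F)F)
Why: Silylation of the hindered C8–OH prevents retro-aldol and elimination in the later lactol/Wittig steps.

Step 9
Reactants: 10 methyl (2R,3R,5S)-2-allyl-3-(TBS-oxy)-7-(TBDPS-oxy)-5-methylheptanoate
Product: 13 (3R)-3-[(1R,3S)-1-(TBS-oxy)-5-(TBDPS-oxy)-3-methylpentyl]oxolan-2-one, via aldehyde 11 (not isolated), via hydroxy ester 12 (not isolated)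
Conditions: O3, CH2Cl2/MeOH (4:1), −78 °C; NaBH4 (4 equiv), −78 → 0 °C; then PPTS (cat.), toluene, 60 °C
Reagents that add atoms: ozone ([O-][O+]=O)
Why: Ozonolysis with reductive work-up turns the allyl group into CH2CH2OH (C11–C12), which lactonises onto the methyl ester; this is the only alkene in the molecule at this stage and C7 is not touched.

Step 10
Reactants: 13 (3R)-3-[(1R,3S)-1-(TBS-oxy)-5-(TBDPS-oxy)-3-methylpentyl]oxolan-2-one
Product: 14 (3R)-3-[(1R,3S)-1-(TBS-oxy)-5-(TBDPS-oxy)-3-methylpentyl]oxolan-2-ol (anomers)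
Conditions: DIBAL-H (1.1 equiv), CH2Cl2, −78 °C; Rochelle salt
Reagents that add atoms: none
Why: Partial reduction of a γ-lactone at −78 °C stops at the lactol, a masked C6 aldehyde.

Step 11
Reactants: 14 (3R)-3-[(1R,3S)-1-(TBS-oxy)-5-(TBDPS-oxy)-3-methylpentyl]oxolan-2-ol
Product: 15 (3S,4R,6S)-4-(TBS-oxy)-8-(TBDPS-oxy)-3-ethenyl-6-methyloctan-1-ol
Conditions: Ph3PCH3Br (4 equiv), KHMDS (3.8 equiv), THF, 0 °C; add 14, 0 °C → rt
Reagents that add atoms: methyltriphenylphosphonium bromide (C[P+](c1ccccc1)(c1ccccc1)c1ccccc1.[Br-])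
Why: Wittig methylenation of the lactol's open form installs the C7 vinyl group and frees C12–OH; excess salt-free ylide at low temperature keeps C7 from epimerising.

Step 12
Reactants: 15 (3S,4R,6S)-4-(TBS-oxy)-8-(TBDPS-oxy)-3-ethenyl-6-methyloctan-1-ol
Product: 16 (3S,4R,6S)-4-(TBS-oxy)-8-(TBDPS-oxy)-3-ethenyl-6-methyloctyl 4-methoxybenzyl ether
Conditions: NaH (1.5 equiv), PMBCl (1.3 equiv), Bu4NI (cat.), DMF, 0 °C → rt
Reagents that add atoms: 4-methoxybenzyl chloride (COc1ccc(CCl)cc1)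
Why: Williamson etherification masks C12–OH with a group orthogonal to the silyl ethers and to the later acetonide.

Step 13
Reactants: 16 (3S,4R,6S)-4-(TBS-oxy)-8-(TBDPS-oxy)-3-ethenyl-6-methyloctyl 4-methoxybenzyl ether
Product: 17 (3S,5R,6S)-6-ethenyl-8-(PMB-oxy)-3-methyloctane-1,5-diol
Conditions: TBAF (4 equiv), THF, rt → 45 °C
Reagents that add atoms: none
Why: Fluoride removes both silyl ethers and leaves the PMB ether and vinyl group, exposing the C5/C8 1,5-diol.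

Step 14
Reactants: 17 (3S,5R,6S)-6-ethenyl-8-(PMB-oxy)-3-methyloctane-1,5-diol
Product: 19 (4R,6R)-6-[(3S)-5-(PMB-oxy)pent-1-en-3-yl]-4-methyloxan-2-one, via lactol 18 (not isolated)
Conditions: TEMPO (0.2 equiv), PhI(OAc)2 (2.5 equiv), CH2Cl2, rt
Reagents that add atoms: none
Why: TEMPO oxidises only the primary alcohol; the aldehyde is trapped by C8–OH and oxidised on to the δ-lactone, a cis-4,6-disubstituted, all-equatorial template.

Step 15
Reactants: 19 (4R,6R)-6-[(3S)-5-(PMB-oxy)pent-1-en-3-yl]-4-methyloxan-2-one; 20 3-(TBS-oxy)propanal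
Product: 21 (3R,4R,6R)-3-[3-(TBS-oxy)-1-hydroxypropyl]-6-[(3S)-5-(PMB-oxy)pent-1-en-3-yl]-4-methyloxan-2-one (carbinol epimers)
Conditions: LDA (1.2 equiv), THF, −78 °C; 20 (1.5 equiv), −78 °C; AcOH quench at −78 °C
Reagents that add atoms: none
Why: Aldol addition of the lactone lithium enolate forms the C1–C2 bond trans to the adjacent C10 methyl; the carbinol configuration is irrelevant because it is erased in step 16.

Step 16
Reactants: 21 (3R,4R,6R)-3-[3-(TBS-oxy)-1-hydroxypropyl]-6-[(3S)-5-(PMB-oxy)pent-1-en-3-yl]-4-methyloxan-2-one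
Product: 22 (3R,4R,6R)-3-[3-(TBS-oxy)propanoyl]-6-[(3S)-5-(PMB-oxy)pent-1-en-3-yl]-4-methyloxan-2-one
Conditions: Dess–Martin periodinane (1.5 equiv), NaHCO3, CH2Cl2, 0 °C → rt
Reagents that add atoms: none
Why: Buffered Dess–Martin oxidation gives the β-keto lactone, whose acidic C1 equilibrates to the all-equatorial isomer (acyl trans to the C10 methyl).

Step 17
Reactants: 22 (3R,4R,6R)-3-[3-(TBS-oxy)propanoyl]-6-[(3S)-5-(PMB-oxy)pent-1-en-3-yl]-4-methyloxan-2-one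
Product: 23 (3R,4R,6R)-3-[(1S)-3-(TBS-oxy)-1-hydroxypropyl]-6-[(3S)-5-(PMB-oxy)pent-1-en-3-yl]-4-methyloxan-2-one
Conditions: Zn(BH4)2 (2 equiv, 0.15 M in Et2O), CH2Cl2, −40 → −10 °C; aq NH4Cl
Reagents that add atoms: none
Why: Chelation-controlled reduction: zinc bridges the ketone and lactone carbonyls and hydride enters from the C1–H face, away from ring carbon C10, giving the syn (2S) carbinol.

Step 18
Reactants: 23 (3R,4R,6R)-3-[(1S)-3-(TBS-oxy)-1-hydroxypropyl]-6-[(3S)-5-(PMB-oxy)pent-1-en-3-yl]-4-methyloxan-2-one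
Product: 25 (3R,4R,6R)-3-[(4S)-2,2-dimethyl-1,3-dioxan-4-yl]-6-[(3S)-5-(PMB-oxy)pent-1-en-3-yl]-4-methyloxan-2-one, via diol 24 (not isolated)
Conditions: HF·pyridine, THF/pyridine, 0 °C; then 2,2-dimethoxypropane, PPTS (cat.), CH2Cl2, rt
Reagents that add atoms: 2,2-dimethoxypropane (COC(C)(C)OC)
Why: Mildly acidic desilylation and immediate acetonide formation tie up the C2/C4 diol as a compact dioxane before the diol can translactonise.

Step 19
Reactants: 25 (3R,4R,6R)-3-[(4S)-2,2-dimethyl-1,3-dioxan-4-yl]-6-[(3S)-5-(PMB-oxy)pent-1-en-3-yl]-4-methyloxan-2-one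
Product: 26 (2R,3R,5R,6S)-2-[(4S)-2,2-dimethyl-1,3-dioxan-4-yl]-6-ethenyl-5-hydroxy-N-methoxy-8-(PMB-oxy)-N,3-dimethyloctanamide
Conditions: MeNH(OMe)·HCl (5 equiv), AlMe3 (5 equiv), CH2Cl2, 0 °C → rt
Reagents that add atoms: N,O-dimethylhydroxylamine hydrochloride (CNOC.Cl)
Why: Non-basic Weinreb aminolysis opens the template lactone without epimerising C1 or eliminating the β-alkoxy group, and frees C8–OH.

Step 20
Reactants: 26 (2R,3R,5R,6S)-2-[(4S)-2,2-dimethyl-1,3-dioxan-4-yl]-6-ethenyl-5-hydroxy-N-methoxy-8-(PMB-oxy)-N,3-dimethyloctanamide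
Product: 27 (2R,3R,5R,6S)-2-[(4S)-2,2-dimethyl-1,3-dioxan-4-yl]-6-ethenyl-N-methoxy-8-(PMB-oxy)-N,3-dimethyl-5-(TES-oxy)octanamide
Conditions: TESCl (1.5 equiv), imidazole (3 equiv), DMF, 0 °C
Reagents that add atoms: chlorotriethylsilane (CC[Si](Cl)(CC)CC)
Why: Silylation of C8–OH stops relactonisation and hemiketal formation in the next two steps.

Step 21
Reactants: 27 (2R,3R,5R,6S)-2-[(4S)-2,2-dimethyl-1,3-dioxan-4-yl]-6-ethenyl-N-methoxy-8-(PMB-oxy)-N,3-dimethyl-5-(TES-oxy)octanamide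
Product: 28 (3R,4R,6R,7S)-3-[(4S)-2,2-dimethyl-1,3-dioxan-4-yl]-7-ethenyl-9-(PMB-oxy)-4-methyl-6-(TES-oxy)nonan-2-one
Conditions: MeMgBr (3 equiv), THF, −20 → 0 °C; aq NH4Cl
Reagents that add atoms: methylmagnesium bromide (C[Mg]Br)
Why: Weinreb ketone synthesis: the chelated tetrahedral intermediate prevents over-addition and delivers the methyl ketone (C5 with its methyl, C15).

Step 22
Reactants: 28 (3R,4R,6R,7S)-3-[(4S)-2,2-dimethyl-1,3-dioxan-4-yl]-7-ethenyl-9-(PMB-oxy)-4-methyl-6-(TES-oxy)nonan-2-one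
Product: 29 (4S)-4-[(3S,4R,6R,7S)-7-ethenyl-9-(PMB-oxy)-2,4-dimethyl-6-(TES-oxy)non-1-en-3-yl]-2,2-dimethyl-1,3-dioxane
Conditions: Cp2TiMe2 (3 equiv), toluene, 70 °C, dark
Reagents that add atoms: dimethyltitanocene (C[Ti](C)(C1C=CC=C1)C1C=CC=C1)
Why: Petasis methylenation is non-basic, so the α-stereocentre C1 and the β-alkoxy group survive while the ketone becomes the isopropenyl group.

Step 23
Reactants: 29 (4S)-4-[(3S,4R,6R,7S)-7-ethenyl-9-(PMB-oxy)-2,4-dimethyl-6-(TES-oxy)non-1-en-3-yl]-2,2-dimethyl-1,3-dioxane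
Product: 30 (3S,4R,6R,7S)-7-[(4S)-2,2-dimethyl-1,3-dioxan-4-yl]-3-ethenyl-6,8-dimethyl-4-(TES-oxy)non-8-en-1-ol
Conditions: DDQ (1.5 equiv), CH2Cl2/pH 7 buffer (10:1), 0 °C
Reagents that add atoms: none
Why: Oxidative cleavage of the PMB ether frees C12–OH; C8 is still silylated, so no cyclic PMP acetal can form, and the acetonide and alkenes are inert.

Step 24
Reactants: 30 (3S,4R,6R,7S)-7-[(4S)-2,2-dimethyl-1,3-dioxan-4-yl]-3-ethenyl-6,8-dimethyl-4-(TES-oxy)non-8-en-1-ol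
Product: 31 (3S,4R,6R,7S)-7-[(4S)-2,2-dimethyl-1,3-dioxan-4-yl]-3-ethenyl-6,8-dimethylnon-8-ene-1,4-diol
Conditions: TBAF (1.5 equiv), THF, 0 °C → rt
Reagents that add atoms: none
Why: Fluoride removes the TES ether only, giving the C8/C12 1,4-diol.

Step 25
Reactants: 31 (3S,4R,6R,7S)-7-[(4S)-2,2-dimethyl-1,3-dioxan-4-yl]-3-ethenyl-6,8-dimethylnon-8-ene-1,4-diol
Product: 33 (4S,5R)-5-[(2R,3S)-3-[(4S)-2,2-dimethyl-1,3-dioxan-4-yl]-2,4-dimethylpent-4-en-1-yl]-4-ethenyloxolan-2-one, via lactol 32 (not isolated)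
Conditions: TEMPO (0.2 equiv), PhI(OAc)2 (3 equiv), CH2Cl2, rt
Reagents that add atoms: none
Why: Chemoselective TEMPO oxidation of the primary alcohol and lactol oxidation close the γ-lactone; its cis arrangement (vinyl and C9 chain on one face) follows from the C7/C8 configurations set in steps 6 and 7.

Step 26
Reactants: 33 (4S,5R)-5-[(2R,3S)-3-[(4S)-2,2-dimethyl-1,3-dioxan-4-yl]-2,4-dimethylpent-4-en-1-yl]-4-ethenyloxolan-2-one
Product: 34 (3aS,6S,7R,8aR)-6-[(4S)-2,2-dimethyl-1,3-dioxan-4-yl]-5,7-dimethyl-3,3a,6,7,8,8a-hexahydro-2H-cyclohepta[b]furan-2-one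
Conditions: Grubbs II (10 mol%), toluene (2 mM), 80 °C, Ar sparge
Reagents that add atoms: none
Why: Ring-closing metathesis between the vinyl and isopropenyl groups, held cis on the lactone, forms the trisubstituted C5=C6 cycloheptene with loss of ethylene and no change at any stereocentre.

Step 27
Reactants: 34 (3aS,6S,7R,8aR)-6-[(4S)-2,2-dimethyl-1,3-dioxan-4-yl]-5,7-dimethyl-3,3a,6,7,8,8a-hexahydro-2H-cyclohepta[b]furan-2-one
Product: 37 (3aR,6S,7R,8aR)-6-[(4S)-2,2-dimethyl-1,3-dioxan-4-yl]-5,7-dimethyl-3-methylidene-3,3a,6,7,8,8a-hexahydro-2H-cyclohepta[b]furan-2-one, via Mannich base 35 (not isolated), via ammonium iodide 36 (not isolated)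
Conditions: LDA (1.5 equiv), THF, −78 °C; CH2=NMe2+ I− (4 equiv), −78 °C → rt; MeI (excess), CH2Cl2/MeOH, rt; sat. aq NaHCO3, rt
Reagents that add atoms: Eschenmoser's salt (C=[N+](C)C.[I-])
Why: Eschenmoser α-methylenation (enolate Mannich reaction, quaternisation, β-elimination) installs the exo-methylene; C11 becomes sp2, so no new stereocentre remains.

Step 28
Reactants: 37 (3aR,6S,7R,8aR)-6-[(4S)-2,2-dimethyl-1,3-dioxan-4-yl]-5,7-dimethyl-3-methylidene-3,3a,6,7,8,8a-hexahydro-2H-cyclohepta[b]furan-2-one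
Product: 38 (3aR,6S,7R,8aR)-6-[(1S)-1,3-dihydroxypropyl]-5,7-dimethyl-3-methylidene-3,3a,6,7,8,8a-hexahydro-2H-cyclohepta[b]furan-2-one
Conditions: AcOH/THF/H2O (3:1:1), 45 °C
Reagents that add atoms: none
Why: Mild acid hydrolysis of the acetonide frees the C2/C4 diol without affecting the α-methylene lactone or the ring alkene.

Step 29
Reactants: 38 (3aR,6S,7R,8aR)-6-[(1S)-1,3-dihydroxypropyl]-5,7-dimethyl-3-methylidene-3,3a,6,7,8,8a-hexahydro-2H-cyclohepta[b]furan-2-one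
Product: 39 (3S)-3-[(3aR,6S,7R,8aR)-5,7-dimethyl-3-methylidene-2-oxo-3,3a,6,7,8,8a-hexahydro-2H-cyclohepta[b]furan-6-yl]-3-hydroxypropyl acetate
Conditions: Candida antarctica lipase B (immobilised), vinyl acetate (5 equiv), MTBE, 30 °C
Reagents that add atoms: vinyl acetate (CC(=O)OC=C)
Why: Lipase-catalysed irreversible transesterification acetylates only the unhindered primary C4–OH under neutral conditions and leaves the hindered C2–OH free.

Step 30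
Reactants: 39 (3S)-3-[(3aR,6S,7R,8aR)-5,7-dimethyl-3-methylidene-2-oxo-3,3a,6,7,8,8a-hexahydro-2H-cyclohepta[b]furan-6-yl]-3-hydroxypropyl acetate; 40 angelic acid
Product: 42 (1S)-3-acetoxy-1-[(3aR,6S,7R,8aR)-5,7-dimethyl-3-methylidene-2-oxo-3,3a,6,7,8,8a-hexahydro-2H-cyclohepta[b]furan-6-yl]propyl (2Z)-2-methylbut-2-enoate, via mixed anhydride 41 (not isolated)
Conditions: 40 (3 equiv), 2,4,6-trichlorobenzoyl chloride (3 equiv), Et3N (3.3 equiv), toluene, rt, 2 h; add 39, 80 °C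
Reagents that add atoms: none
Why: Yamaguchi esterification through the mixed anhydride without DMAP acylates the secondary alcohol at the angeloyl carbonyl with retention at C2 and minimal Z→E isomerisation to the tiglate.

## Compound list

1 | dimethyl 3-methylpentanedioate | COC(=O)CC(C)CC(=O)OC | starting material
2 | (3R)-5-methoxy-3-methyl-5-oxopentanoic acid | OC(=O)C[C@@H](C)CC(=O)OC | intermediate
3 | (3S)-5-hydroxy-3-methylpentanoic acid | OC(=O)C[C@@H](C)CCO | intermediate (not isolated)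
4 | (4S)-4-methyloxan-2-one | O=C1C[C@@H](C)CCO1 | intermediate
5 | (3S)-5-hydroxy-N-methoxy-N,3-dimethylpentanamide | CON(C)C(=O)C[C@@H](C)CCO | intermediate
6 | (3S)-5-(TBDPS-oxy)-N-methoxy-N,3-dimethylpentanamide | CON(C)C(=O)C[C@@H](C)CCO[Si](c1ccccc1)(c1ccccc1)C(C)(C)C | intermediate
7 | methyl (5S)-7-(TBDPS-oxy)-5-methyl-3-oxoheptanoate | COC(=O)CC(=O)C[C@@H](C)CCO[Si](c1ccccc1)(c1ccccc1)C(C)(C)C | intermediate
8 | methyl (3R,5S)-7-(TBDPS-oxy)-3-hydroxy-5-methylheptanoate | COC(=O)C[C@H](O)C[C@@H](C)CCO[Si](c1ccccc1)(c1ccccc1)C(C)(C)C | intermediate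
9 | methyl (2R,3R,5S)-2-allyl-7-(TBDPS-oxy)-3-hydroxy-5-methylheptanoate | COC(=O)[C@H](CC=C)[C@H](O)C[C@@H](C)CCO[Si](c1ccccc1)(c1ccccc1)C(C)(C)C | intermediate
10 | methyl (2R,3R,5S)-2-allyl-3-(TBS-oxy)-7-(TBDPS-oxy)-5-methylheptanoate | COC(=O)[C@H](CC=C)[C@H](O[Si](C)(C)C(C)(C)C)C[C@@H](C)CCO[Si](c1ccccc1)(c1ccccc1)C(C)(C)C | intermediate
11 | methyl (2R,3R,5S)-3-(TBS-oxy)-7-(TBDPS-oxy)-5-methyl-2-(2-oxoethyl)heptanoate | COC(=O)[C@H](CC=O)[C@H](O[Si](C)(C)C(C)(C)C)C[C@@H](C)CCO[Si](c1ccccc1)(c1ccccc1)C(C)(C)C | intermediate (not isolated)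
12 | methyl (2R,3R,5S)-3-(TBS-oxy)-7-(TBDPS-oxy)-2-(2-hydroxyethyl)-5-methylheptanoate | COC(=O)[C@H](CCO)[C@H](O[Si](C)(C)C(C)(C)C)C[C@@H](C)CCO[Si](c1ccccc1)(c1ccccc1)C(C)(C)C | intermediate (not isolated)
13 | (3R)-3-[(1R,3S)-1-(TBS-oxy)-5-(TBDPS-oxy)-3-methylpentyl]oxolan-2-one | O=C1OCC[C@@H]1[C@H](O[Si](C)(C)C(C)(C)C)C[C@@H](C)CCO[Si](c1ccccc1)(c1ccccc1)C(C)(C)C | intermediate
14 | (3R)-3-[(1R,3S)-1-(TBS-oxy)-5-(TBDPS-oxy)-3-methylpentyl]oxolan-2-ol (anomers) | OC1OCC[C@@H]1[C@H](O[Si](C)(C)C(C)(C)C)C[C@@H](C)CCO[Si](c1ccccc1)(c1ccccc1)C(C)(C)C | intermediate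
15 | (3S,4R,6S)-4-(TBS-oxy)-8-(TBDPS-oxy)-3-ethenyl-6-methyloctan-1-ol | C=C[C@H](CCO)[C@H](O[Si](C)(C)C(C)(C)C)C[C@@H](C)CCO[Si](c1ccccc1)(c1ccccc1)C(C)(C)C | intermediate
16 | (3S,4R,6S)-4-(TBS-oxy)-8-(TBDPS-oxy)-3-ethenyl-6-methyloctyl 4-methoxybenzyl ether | C=C[C@H](CCOCc1ccc(OC)cc1)[C@H](O[Si](C)(C)C(C)(C)C)C[C@@H](C)CCO[Si](c1ccccc1)(c1ccccc1)C(C)(C)C | intermediate
17 | (3S,5R,6S)-6-ethenyl-8-(PMB-oxy)-3-methyloctane-1,5-diol | C=C[C@H](CCOCc1ccc(OC)cc1)[C@H](O)C[C@@H](C)CCO | intermediate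
18 | (4R,6R)-6-[(3S)-5-(PMB-oxy)pent-1-en-3-yl]-4-methyloxan-2-ol | OC1C[C@H](C)C[C@@H](O1)[C@H](C=C)CCOCc1ccc(OC)cc1 | intermediate (not isolated)
19 | (4R,6R)-6-[(3S)-5-(PMB-oxy)pent-1-en-3-yl]-4-methyloxan-2-one | O=C1C[C@H](C)C[C@@H](O1)[C@H](C=C)CCOCc1ccc(OC)cc1 | intermediate
20 | 3-(TBS-oxy)propanal | O=CCCO[Si](C)(C)C(C)(C)C | starting material
21 | (3R,4R,6R)-3-[3-(TBS-oxy)-1-hydroxypropyl]-6-[(3S)-5-(PMB-oxy)pent-1-en-3-yl]-4-methyloxan-2-one (carbinol epimers) | O=C1[C@@H](C(O)CCO[Si](C)(C)C(C)(C)C)[C@H](C)C[C@@H](O1)[C@H](C=C)CCOCc1ccc(OC)cc1 | intermediate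
22 | (3R,4R,6R)-3-[3-(TBS-oxy)propanoyl]-6-[(3S)-5-(PMB-oxy)pent-1-en-3-yl]-4-methyloxan-2-one | O=C1[C@@H](C(=O)CCO[Si](C)(C)C(C)(C)C)[C@H](C)C[C@@H](O1)[C@H](C=C)CCOCc1ccc(OC)cc1 | intermediate
23 | (3R,4R,6R)-3-[(1S)-3-(TBS-oxy)-1-hydroxypropyl]-6-[(3S)-5-(PMB-oxy)pent-1-en-3-yl]-4-methyloxan-2-one | O=C1[C@@H]([C@@H](O)CCO[Si](C)(C)C(C)(C)C)[C@H](C)C[C@@H](O1)[C@H](C=C)CCOCc1ccc(OC)cc1 | intermediate
24 | (3R,4R,6R)-3-[(1S)-1,3-dihydroxypropyl]-6-[(3S)-5-(PMB-oxy)pent-1-en-3-yl]-4-methyloxan-2-one | O=C1[C@@H]([C@@H](O)CCO)[C@H](C)C[C@@H](O1)[C@H](C=C)CCOCc1ccc(OC)cc1 | intermediate (not isolated)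
25 | (3R,4R,6R)-3-[(4S)-2,2-dimethyl-1,3-dioxan-4-yl]-6-[(3S)-5-(PMB-oxy)pent-1-en-3-yl]-4-methyloxan-2-one | O=C1[C@@H]([C@@H]2CCOC(C)(C)O2)[C@H](C)C[C@@H](O1)[C@H](C=C)CCOCc1ccc(OC)cc1 | intermediate
26 | (2R,3R,5R,6S)-2-[(4S)-2,2-dimethyl-1,3-dioxan-4-yl]-6-ethenyl-5-hydroxy-N-methoxy-8-(PMB-oxy)-N,3-dimethyloctanamide | CON(C)C(=O)[C@@H]([C@@H]1CCOC(C)(C)O1)[C@H](C)C[C@@H](O)[C@H](C=C)CCOCc1ccc(OC)cc1 | intermediate
27 | (2R,3R,5R,6S)-2-[(4S)-2,2-dimethyl-1,3-dioxan-4-yl]-6-ethenyl-N-methoxy-8-(PMB-oxy)-N,3-dimethyl-5-(TES-oxy)octanamide | CON(C)C(=O)[C@@H]([C@@H]1CCOC(C)(C)O1)[C@H](C)C[C@@H](O[Si](CC)(CC)CC)[C@H](C=C)CCOCc1ccc(OC)cc1 | intermediate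
28 | (3R,4R,6R,7S)-3-[(4S)-2,2-dimethyl-1,3-dioxan-4-yl]-7-ethenyl-9-(PMB-oxy)-4-methyl-6-(TES-oxy)nonan-2-one | CC(=O)[C@@H]([C@@H]1CCOC(C)(C)O1)[C@H](C)C[C@@H](O[Si](CC)(CC)CC)[C@H](C=C)CCOCc1ccc(OC)cc1 | intermediate
29 | (4S)-4-[(3S,4R,6R,7S)-7-ethenyl-9-(PMB-oxy)-2,4-dimethyl-6-(TES-oxy)non-1-en-3-yl]-2,2-dimethyl-1,3-dioxane | C=C(C)[C@@H]([C@@H]1CCOC(C)(C)O1)[C@H](C)C[C@@H](O[Si](CC)(CC)CC)[C@H](C=C)CCOCc1ccc(OC)cc1 | intermediate
30 | (3S,4R,6R,7S)-7-[(4S)-2,2-dimethyl-1,3-dioxan-4-yl]-3-ethenyl-6,8-dimethyl-4-(TES-oxy)non-8-en-1-ol | C=C(C)[C@@H]([C@@H]1CCOC(C)(C)O1)[C@H](C)C[C@@H](O[Si](CC)(CC)CC)[C@H](C=C)CCO | intermediate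
31 | (3S,4R,6R,7S)-7-[(4S)-2,2-dimethyl-1,3-dioxan-4-yl]-3-ethenyl-6,8-dimethylnon-8-ene-1,4-diol | C=C(C)[C@@H]([C@@H]1CCOC(C)(C)O1)[C@H](C)C[C@@H](O)[C@H](C=C)CCO | intermediate
32 | (4S,5R)-5-[(2R,3S)-3-[(4S)-2,2-dimethyl-1,3-dioxan-4-yl]-2,4-dimethylpent-4-en-1-yl]-4-ethenyloxolan-2-ol | C=C(C)[C@@H]([C@@H]1CCOC(C)(C)O1)[C@H](C)C[C@H]1OC(O)C[C@H]1C=C | intermediate (not isolated)
33 | (4S,5R)-5-[(2R,3S)-3-[(4S)-2,2-dimethyl-1,3-dioxan-4-yl]-2,4-dimethylpent-4-en-1-yl]-4-ethenyloxolan-2-one | C=C(C)[C@@H]([C@@H]1CCOC(C)(C)O1)[C@H](C)C[C@H]1OC(=O)C[C@H]1C=C | intermediate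
34 | (3aS,6S,7R,8aR)-6-[(4S)-2,2-dimethyl-1,3-dioxan-4-yl]-5,7-dimethyl-3,3a,6,7,8,8a-hexahydro-2H-cyclohepta[b]furan-2-one | C1C(=O)O[C@@H]2C[C@@H](C)[C@H]([C@@H]3CCOC(C)(C)O3)C(C)=C[C@H]12 | intermediate
35 | 3-[(dimethylamino)methyl] derivative of 34 (C3 epimers) | CN(C)CC1C(=O)O[C@@H]2C[C@@H](C)[C@H]([C@@H]3CCOC(C)(C)O3)C(C)=C[C@H]12 | intermediate (not isolated)
36 | 3-[(trimethylammonio)methyl] derivative of 34, iodide | C[N+](C)(C)CC1C(=O)O[C@@H]2C[C@@H](C)[C@H]([C@@H]3CCOC(C)(C)O3)C(C)=C[C@H]12.[I-] | intermediate (not isolated)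
37 | (3aR,6S,7R,8aR)-6-[(4S)-2,2-dimethyl-1,3-dioxan-4-yl]-5,7-dimethyl-3-methylidene-3,3a,6,7,8,8a-hexahydro-2H-cyclohepta[b]furan-2-one | C=C1C(=O)O[C@@H]2C[C@@H](C)[C@H]([C@@H]3CCOC(C)(C)O3)C(C)=C[C@H]12 | intermediate
38 | (3aR,6S,7R,8aR)-6-[(1S)-1,3-dihydroxypropyl]-5,7-dimethyl-3-methylidene-3,3a,6,7,8,8a-hexahydro-2H-cyclohepta[b]furan-2-one | C=C1C(=O)O[C@@H]2C[C@@H](C)[C@H]([C@@H](O)CCO)C(C)=C[C@H]12 | intermediate
39 | (3S)-3-[(3aR,6S,7R,8aR)-5,7-dimethyl-3-methylidene-2-oxo-3,3a,6,7,8,8a-hexahydro-2H-cyclohepta[b]furan-6-yl]-3-hydroxypropyl acetate | C=C1C(=O)O[C@@H]2C[C@@H](C)[C@H]([C@@H](O)CCOC(C)=O)C(C)=C[C@H]12 | intermediate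
40 | angelic acid, (2Z)-2-methylbut-2-enoic acid | C/C=C(/C)C(=O)O | starting material
41 | angelic 2,4,6-trichlorobenzoic anhydride | C/C=C(/C)C(=O)OC(=O)c1c(Cl)cc(Cl)cc1Cl | intermediate (not isolated)
42 | (1S)-3-acetoxy-1-[(3aR,6S,7R,8aR)-5,7-dimethyl-3-methylidene-2-oxo-3,3a,6,7,8,8a-hexahydro-2H-cyclohepta[b]furan-6-yl]propyl (2Z)-2-methylbut-2-enoate | C=C1C(=O)O[C@@H]2C[C@@H](C)[C@H]([C@H](CCOC(C)=O)OC(=O)/C(C)=C\C)C(C)=C[C@H]12 | target

## Step count and risks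

Total step count: 30. Longest linear sequence: 30 steps (1 → 42); 20 and 40 are bought.

The three steps most likely to fail:

**Step 17 (facial selectivity of the ketone reduction at C2).** If chelate control by zinc is poor for this 2-acyl lactone, the fallback replaces substrate control with catalyst control. It sets out from 22 and returns at 23: (R)-Me-CBS oxazaborolidine (0.3 equiv) with catecholborane in toluene at −60 °C reduces the ketone with the branched C1 side as the large group and CH2CH2OTBS as the small group, giving the (S)-carbinol. The minor epimer is re-oxidised to 22 and recycled. This detour makes no compound outside the list (none F0).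

**Step 26 (ring-closing metathesis to a trisubstituted cycloheptene from a hindered isopropenyl group).** The fallback closes the same C5=C6 bond by carbonyl coupling instead of olefin metathesis. It sets out from 28 and returns at 34. Lemieux–Johnson cleavage of the vinyl group (cat. OsO4, NaIO4, 2,6-lutidine, dioxane/H2O) gives the keto-aldehyde F1. Intramolecular McMurry coupling (TiCl3(DME)1.5, Zn–Cu, DME, reflux, slow addition) gives the cycloheptene F2. DDQ then gives the primary alcohol F3, TBAF gives the diol F4, and TEMPO/PhI(OAc)2 lactonises F4 to 34.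

**Step 30 (angeloylation of the hindered C2–OH without isomerisation to the tiglate).** The fallback builds the Z-alkene on the substrate instead of transferring a preformed angeloyl group. It sets out from 39 and returns at 42. Acylation of 39 with 2-[bis(2,2,2-trifluoroethoxy)phosphoryl]propanoic acid (DCC, cat. DMAP, CH2Cl2) gives the phosphonate ester F5. Still–Gennari olefination of F5 with acetaldehyde (KHMDS, 18-crown-6, THF, −78 °C) gives the (Z)-2-methylbut-2-enoate 42 directly.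

## Further compounds

F0 | step 17 | none | none
F1 | step 26 | (2R,3R,5R,6R)-6-[(4S)-2,2-dimethyl-1,3-dioxan-4-yl]-2-[2-(PMB-oxy)ethyl]-5-methyl-7-oxo-3-(TES-oxy)octanal | CC(=O)[C@@H]([C@@H]1CCOC(C)(C)O1)[C@H](C)C[C@@H](O[Si](CC)(CC)CC)[C@H](C=O)CCOCc1ccc(OC)cc1
F2 | step 26 | (4S)-4-[(1S,4S,5R,7R)-4-[2-(PMB-oxy)ethyl]-2,7-dimethyl-5-(TES-oxy)cyclohept-2-en-1-yl]-2,2-dimethyl-1,3-dioxane | CC1=C[C@H](CCOCc2ccc(OC)cc2)[C@H](O[Si](CC)(CC)CC)C[C@@H](C)[C@@H]1[C@@H]1CCOC(C)(C)O1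
F3 | step 26 | 2-[(1S,4S,5R,7R)-4-[(4S)-2,2-dimethyl-1,3-dioxan-4-yl]-3,5-dimethyl-7-(TES-oxy)cyclohept-2-en-1-yl]ethan-1-ol | CC1=C[C@H](CCO)[C@H](O[Si](CC)(CC)CC)C[C@@H](C)[C@@H]1[C@@H]1CCOC(C)(C)O1
F4 | step 26 | 2-[(1S,4S,5R,7R)-4-[(4S)-2,2-dimethyl-1,3-dioxan-4-yl]-7-hydroxy-3,5-dimethylcyclohept-2-en-1-yl]ethan-1-ol | CC1=C[C@H](CCO)[C@H](O)C[C@@H](C)[C@@H]1[C@@H]1CCOC(C)(C)O1
F5 | step 30 | (1S)-3-acetoxy-1-[(3aR,6S,7R,8aR)-5,7-dimethyl-3-methylidene-2-oxo-3,3a,6,7,8,8a-hexahydro-2H-cyclohepta[b]furan-6-yl]propyl 2-[bis(2,2,2-trifluoroethoxy)phosphoryl]propanoate | C=C1C(=O)O[C@@H]2C[C@@H](C)[C@H]([C@H](CCOC(C)=O)OC(=O)C(C)P(=O)(OCC(F)(F)F)OCC(F)(F)F)C(C)=C[C@H]12
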